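The earlier runs and the new flask are simulated on assumed constants, and the scatter is random.

If free base is what pays for each turn of this reaction, I should price a turn before I trust any computed curve.

| flask | solid electrophile | free base | protonated nucleophile | remark | time |
|---|---|---|---|---|---|
| west | 0.050 M | 0.094 M | 0.10 M | run made earlier |  |
| south | 0.050 M | 0.16 M | 0.10 M | run made earlier |  |
| south-west | 0.050 M | 0.22 M | 0.10 M | run made earlier |  |
| amber | 0.050 M | 0.100 M | 0.100 M |  | 2.0 h |
| grey | 0.050 M | 0.150 M | 0.100 M |  | 2.0 h |
| ochre | 0.050 M | 0.230 M | 0.100 M |  | 2.0 h |

- west (time / min: solid electrophile / %, target / %): 8.00: 13.0, 35.8; 20.0: 0, 59.9; 40.0: 0, 64.3; 60.0: 0, 64.1; 80.0: 1.4, 62.8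
- south (time / min: solid electrophile / %, target / %): 8.00: 8.7, 40.3; 20.0: 0, 55.6; 40.0: 0, 44.3; 60.0: 0.1, 34.8; 80.0: 0.4, 27.4
- south-west (time / min: solid electrophile / %, target / %): 8.00: 6.2, 39.0; 20.0: 0.5, 43.8; 40.0: 0, 23.8; 60.0: 0.1, 12.3; 80.0: 0, 6.0

(standard deviation of a reading: 0.5 percentage points)

1. part of the solid electrophile that has reacted (what has only dissolved counts as not reacted) at the end, amber
2. part of the solid electrophile that has reacted (what has only dissolved counts as not reacted) at the end, grey
3. part of the solid electrophile that has reacted (what has only dissolved counts as not reacted) at the end, ochre
4. what raising the concentration of free base from its lowest to its highest value here does to the part of the solid electrophile that has reacted (what has only dissolved counts as not reacted) (changes below 5 percentage points count as none) (no change / it falls / it rises)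

- at the start none of the solid electrophile is in solution
- what has only dissolved of solid electrophile counts as not reacted

I start with the main step as I suppose it: electrophile meets nucleophile, one free base frees that nucleophile from protonated nucleophile, and a second takes up the acid set free. A charge of 0.050 M would then cost 0.100 M, about what amber holds and more than west's 0.094 M.

Next I add the loss of target to free base, which I suppose costs one more free base per turn without altering what has reacted. In the south-west run target falls from 43.8% to 6.0% between 20.0 min and 80.0 min, a reading of 0.0331 min⁻¹. Run back to the start, that line gives 85.0%, so I read the other 15.0% as electrophile taking a side path that I assume costs no base. The base bill, two free base for each turn on that share of the charge, is then 0.0850 M.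

What stays unreacted I reckon as a small correction. The west run holds 0.00903 M beyond the bill, enough for 18.1% of the charge to go on from target. Added to its reading of 64.3% of target at 40.0 min, that falls short of 85.0% by 2.6 percentage points. Amber holds 0.0150 M beyond the bill, and grey and ochre hold more, so I take solid electrophile as the limiting reagent in all three and commit to a change under 5 points across them.

The forecast differs, with 78% for amber, 99% for grey, 100% for ochre and the trend it rises: “Conversion therefore rises with base”.

The flask gives 98.4% for amber, >99.9% for grey and >99.9% for ochre, so the trend is no change, a change of 1.6 points.

    electrophile + nucleophile → acid set free + target (k = 0.0550 M⁻¹ s⁻¹)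
    nucleophile + acid set free ⇌ protonated nucleophile, settled at all times (K = 15000 M⁻¹)
    acid set free + free base ⇌ salt of the base, settled at all times (K = 34000 M⁻¹)
    solid electrophile ⇌ electrophile, rate k4*(cs4 - [electrophile]) while solid is left; crystals form when [electrophile] > cs4 (solubility = 36.0 mM, k = 0.00450 s⁻¹)
    free base + target → over-reaction product (k = 0.00950 M⁻¹ s⁻¹)
    2 electrophile → homo dimer (k = 0.0100 M⁻¹ s⁻¹)

Amber has not come to rest at 2.00 h: salt of the base stands at 0.0854 M, close to the bill of 0.0850 M, while 1.60% is still electrophile. Ten times the time brings the reacted part to >99.9%, while target goes from 58.4% to 40.9% and over-reaction product from 24.7% to 43.7%. Homo dimer stays at 15.4%. In ochre the longer time leaves the reacted part where it was.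

Take a neighbour flask like ochre but with 0.092 M of free base: if I keep the bill at 0.0850 M, that leaves 0.00703 M beyond it, so I expect a small shortfall like the one I reckoned for west. Computed, 97.5% has reacted and 2.52% remains as electrophile.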